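(The earlier runs and the new flask were generated by integration from invented constants, and the scatter is random.)

Ochre and teal were my two runs, with equal charges, but teal carried 1.49 times ochre's free catalyst.

common to all: starting material 0.095 M; reagent 0.0902 M; temperature 25 °C

| flask | free catalyst | remark | time |
|---|---|---|---|
| ochre | 0.47 mM | the very flask that is asked about, followed so far |  |
| teal | 0.70 mM | run made earlier |  |
| flask | 0.47 mM |  | 15 min |

ochre run (percent of the starting material charged)

| time / min | target / % | starting material / % |
|---|---|---|
| 2.00 | 31.3 | 59.5 |
| 5.00 | 43.1 | 21.6 |
| 10.0 | 31.0 | 5.6 |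
| 15.0 | 25.0 | 4.5 |

teal run (percent of the starting material charged)

| time / s | target / % | starting material / % |
|---|---|---|
| 10.0 | 4.9 | 94.3 |
| 25.0 | 12.6 | 85.9 |
| 50.0 | 23.4 | 73.5 |
| 80.0 | 33.6 | 59.4 |

(standard deviation of a reading: 0.3 percentage points)

- target taken out counts as made
- what was read earlier has a scatter of 0.3 percentage points, one standard deviation
- additions bring no volume worth counting
- the earlier runs do not show what temperature does; that part of a forecast is a guess

- Sunday's: at 15 min add free catalyst, 50.0% of the amount charged, then wait 15 min
- Saturday's: change nothing and wait 15 min more
- Thursday's: at 15 min take out 90% of the target then present, then wait 15 min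
- Friday's: at 15 min add reagent, 100% of the amount charged, then wait 15 min
- Tuesday's: at 15 min raise the temperature by 15 K, then wait 15 min

1. target, in percent of the starting material first charged, at 15 min
2. the remedy with the largest gain of target, or "none" below 2 percentage points (Sunday's / Saturday's / Thursday's / Friday's / Tuesday's / none)
3. target present, with what was taken out counted in, in percent of the starting material first charged, after Thursday's
4. target present, with what was taken out counted in, in percent of the starting material first charged, after Friday's

Both runs fell short of the charge. I called the gap whatever was neither starting material nor target. Gap per target was 0.208 at teal's last reading and 0.294 at ochre's first. Those two stand at 0.707, and their times at 0.667, so the gap followed the clock despite teal's extra catalyst. Target was leaving by a step of its own.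

With target rising roughly linearly, teal gave a loss constant of 0.00521 s⁻¹, a half-life of 2.22 min. Teal's last reading came sooner than that, so teal stopped with a small gap. Ochre's last came after 6.76 half-lives. Yet that constant would have taken ochre's target from 31.0% to 6.50% between its last readings, and it read 25.0%. So the loss runs back too, and ochre was near a balance.

Gap over target at ochre's last reading was 2.82, and I carried this on as the standing ratio. At a fixed temperature, after a long enough wait, target should be the pool of target and gap divided by one plus this ratio.

So I took 25.0% for now, and waiting gains nothing. Thursday's leaves a smaller pool that refills target, giving 41.6% with the removed part counted. Reagent is the limiting reagent, so Friday's can feed in the last 4.5% of starting material. That makes the whole charge the pool, giving 26.2%, a gain smaller than 2 percentage points. Tuesday's I could only guess at, so I chose Thursday's.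

The forecast differed, with 25%, none, 24.7% and 4%: “Heating speeds the loss.”

The flask stood at 24.9%, and Tuesday's was best, gaining 37 points; Thursday's gave 40.0% and Friday's 24.4%.

    reagent + catalyst intermediate B ⇌ catalyst intermediate C (K = 6.00 L mol⁻¹, k = 69.0 L mol⁻¹ s⁻¹, Ea = 52.0 kJ mol⁻¹, ΔH = 1.00 kJ mol⁻¹)
    catalyst intermediate A → catalyst intermediate B (k = 1.80 s⁻¹, Ea = 66.0 kJ mol⁻¹)
    target ⇌ isomer of the product (K = 3.10, k = 0.00440 s⁻¹, Ea = 89.0 kJ mol⁻¹, ΔH = −90.0 kJ mol⁻¹)
    catalyst intermediate C → free catalyst + target (k = 4.90 s⁻¹, Ea = 66.0 kJ mol⁻¹)
    starting material + free catalyst → catalyst intermediate A (k = 780 L mol⁻¹ s⁻¹, Ea = 45.0 kJ mol⁻¹)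
    (constants at 25 °C)

The gap was isomer of the product, 70.0% at 15.0 min. Run at 40 °C, the same flask held 33.5% isomer of the product against 61.5% target, a standing ratio of 0.545 against ochre's 2.82. For Tuesday's pool, ochre's ratio gives target of 25.0%, and the ratio at 40 °C gives 61.7%.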